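The piperidine N1'–C2' bond is the disconnection. C2' is attached to C6 of ring A, para to the oxygen that becomes O1 and flanked by O5 and O7. With that para oxygen as a free phenol and O5/O7 as identical methyl ethers, a racemic C2' carbinol ionises to one symmetric para-quinone methide. A chiral phosphoric acid then steers the tethered Boc–NH onto the methide carbon, closing the piperidine and fixing (R)-C2' in a single stereoconvergent operation. The precursor is an open-chain Boc-amino benzylic alcohol made from 3,5-dimethoxyphenol and N-Boc-2-piperidone. Afterwards the carbamate is reduced to N-methyl and the flavone is annulated onto the phenol.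

Key step: step 4

Remark on the chemistry: the sense of induction of the chiral phosphoric acid in this closure cannot be predicted with certainty, so the catalyst is defined as the enantiomer that gives the drawn configuration in the first screen.

Step 1
Reactants: 1 3,5-dimethoxyphenol
Product: 2 (3,5-dimethoxyphenoxy)triisopropylsilane
Conditions: i-Pr3SiCl, imidazole, DMF, rt
Reagents that add atoms: triisopropylsilyl chloride, CC(C)[Si](Cl)(C(C)C)C(C)C
Why: Routine O-silylation of a phenol, with the bulky, poorly coordinating triisopropylsilyl group chosen so that the silyloxy oxygen does not direct the lithiation of step 2 and the ether survives n-BuLi.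

Step 2
Reactants: 2 (3,5-dimethoxyphenoxy)triisopropylsilane; 3 tert-butyl 2-oxopiperidine-1-carboxylate
Product: 5 tert-butyl N-{5-[2,6-dimethoxy-4-(triisopropylsilyloxy)phenyl]-5-oxopentyl}carbamate, via aryllithium 4 (not isolated)
Conditions: n-BuLi, TMEDA, THF, 0 °C; then 3, −78 °C; AcOH, −78 °C
Reagents that add atoms: tert-butyl 2-oxopiperidine-1-carboxylate (3), CC(C)(C)OC(=O)N1CCCCC1=O
Why: Directed ortho-lithiation should remove the proton between the two cooperating methoxy groups, and the aryllithium then opens the Boc-activated lactam at its ring carbonyl (acyl substitution with ring opening) to the N-Boc amino ketone, whose di-ortho-substituted carbonyl resists a second addition.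

Step 3
Reactants: 5 tert-butyl N-{5-[2,6-dimethoxy-4-(triisopropylsilyloxy)phenyl]-5-oxopentyl}carbamate
Product: 7 racemic tert-butyl N-[5-hydroxy-5-(4-hydroxy-2,6-dimethoxyphenyl)pentyl]carbamate, via silyl ether alcohol 6 (not isolated)
Conditions: NaBH4, THF–MeOH, 0 °C to rt; then Bu4NF, 0 °C; pH 7 phosphate buffer
Reagents that add atoms: none
Why: Borohydride reduction of the ketone gives the racemic benzylic alcohol (no stereocontrol is needed because step 4 is stereoconvergent) and fluoride desilylation frees the para phenol in the same flask, both under non-acidic conditions that spare the Boc group and the acid-labile carbinol.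

Step 4
Reactants: 7 racemic tert-butyl N-[5-hydroxy-5-(4-hydroxy-2,6-dimethoxyphenyl)pentyl]carbamate
Product: 9 tert-butyl (2R)-2-(4-hydroxy-2,6-dimethoxyphenyl)piperidine-1-carboxylate, via para-quinone methide 8 (not isolated)
Conditions: 3,3'-bis(2,4,6-triisopropylphenyl)-1,1'-binaphthyl-2,2'-diyl hydrogen phosphate (10 mol%, as the enantiomer that leads to the 2R piperidine), 5 Å molecular sieves, toluene (0.01 M), 0 °C
Reagents that add atoms: none
Why: Proposed new method: the phosphoric acid protonates the benzylic hydroxyl of 7, water leaves with help from the para phenol, and the planar para-quinone methide 8 stays hydrogen-bonded and ion-paired to the chiral phosphate, so both enantiomers of 7 converge on one achiral intermediate. The phosphoryl oxygen also binds the carbamate N–H, and nitrogen adds to the exocyclic methide carbon (aza-1,6-addition) with rearomatisation, forming N1'–C2'. The closest known reactions are chiral phosphoric acid catalysed intermolecular 1,6-additions to para-quinone methides generated in situ from 4-hydroxybenzylic alcohols, and acid-catalysed intramolecular substitution of benzylic alcohols by carbamates. The piperidine ring closes in a 6-exo-trig mode. The C2' configuration is under catalyst control, the chiral phosphate pocket differentiating the two faces of the methide. The step needs enantioface selectivity and N-cyclisation in preference to intermolecular C- or O-alkylation: the two identical flanking methoxy groups allow only one methide geometry, the five-atom tether makes closure intramolecular, and high dilution at low temperature should suppress oligomerisation and re-ionisation of the product.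

Step 5
Reactants: 9 tert-butyl (2R)-2-(4-hydroxy-2,6-dimethoxyphenyl)piperidine-1-carboxylate
Product: 10 3,5-dimethoxy-4-[(2R)-1-methylpiperidin-2-yl]phenol
Conditions: LiAlH4, THF, reflux; H2O, aq. NaOH
Reagents that add atoms: none
Why: Hydride reduction of a carbamate to an N-methyl amine, in which the phenol is only deprotonated, the aryl methyl ethers are inert and no bond to C2' is touched, so the configuration is retained and the ionisable carbamate is replaced by a more robust amine before any acidic step.

Step 6
Reactants: 10 3,5-dimethoxy-4-[(2R)-1-methylpiperidin-2-yl]phenol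
Product: 11 1-{6-hydroxy-2,4-dimethoxy-3-[(2R)-1-methylpiperidin-2-yl]phenyl}ethan-1-one
Conditions: BF3·OEt2 (excess, added first), then Ac2O, CH2Cl2, 0 °C to rt; aq. NaHCO3
Reagents that add atoms: acetic anhydride, CC(=O)OC(C)=O
Why: Friedel–Crafts (Fries-type) C-acetylation of a phloroglucinol-type phenol, whose only free ring positions are the two equivalent carbons ortho to the hydroxyl; prior complexation of the amine by BF3 blocks N-acylation and the boron difluoride chelate of the product discourages a second acylation.

Step 7
Reactants: 11 1-{6-hydroxy-2,4-dimethoxy-3-[(2R)-1-methylpiperidin-2-yl]phenyl}ethan-1-one; 12 benzoyl chloride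
Product: 13 1-{6-hydroxy-2,4-dimethoxy-3-[(2R)-1-methylpiperidin-2-yl]phenyl}-3-phenylpropane-1,3-dione
Conditions: LiN(SiMe3)2 (4 equiv), THF, −78 to −10 °C; then 12 (slow addition), −78 °C to rt; aq. NH4Cl
Reagents that add atoms: benzoyl chloride (12), O=C(Cl)c1ccccc1
Why: Crossed Claisen C-benzoylation of the lithium phenoxide–enolate dianion, the one-flask equivalent of Baker–Venkataraman benzoylation and rearrangement; the C2'–H is far too weakly acidic for this base, so the stereocentre is not at risk.

Step 8
Reactants: 13 1-{6-hydroxy-2,4-dimethoxy-3-[(2R)-1-methylpiperidin-2-yl]phenyl}-3-phenylpropane-1,3-dione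
Product: 14 5,7-dimethoxy-6-[(2R)-1-methylpiperidin-2-yl]-2-phenyl-4H-chromen-4-one
Conditions: H2SO4, AcOH, 60 °C
Reagents that add atoms: none
Why: Acid-catalysed cyclodehydration of an ortho-hydroxyaryl 1,3-diketone to the flavone, in which the single free hydroxyl closes ring C so that only the 6-substituted isomer can form, while the protonated amine on the now acyl-deactivated ring should not ionise.

Step 9
Reactants: 14 5,7-dimethoxy-6-[(2R)-1-methylpiperidin-2-yl]-2-phenyl-4H-chromen-4-one
Product: 15 5,7-dihydroxy-6-[(2R)-1-methylpiperidin-2-yl]-2-phenyl-4H-chromen-4-one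
Conditions: BBr3 (excess), CH2Cl2, −78 °C to rt; MeOH, then aq. NaHCO3
Reagents that add atoms: none
Why: Lewis-acid cleavage of aryl methyl ethers, in which the C5 ether is activated by chelation to the C4 carbonyl and the C7 ether, twisted by the C6 substituent, should follow on warming, with the low temperature protecting C2'.

Compound list
1 | 3,5-dimethoxyphenol | COc1cc(O)cc(OC)c1 | starting material
2 | (3,5-dimethoxyphenoxy)triisopropylsilane | COc1cc(O[Si](C(C)C)(C(C)C)C(C)C)cc(OC)c1 | intermediate
3 | tert-butyl 2-oxopiperidine-1-carboxylate | CC(C)(C)OC(=O)N1CCCCC1=O | starting material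
4 | [2,6-dimethoxy-4-(triisopropylsilyloxy)phenyl]lithium (not isolated) | [Li]c1c(OC)cc(O[Si](C(C)C)(C(C)C)C(C)C)cc1OC | intermediate
5 | tert-butyl N-{5-[2,6-dimethoxy-4-(triisopropylsilyloxy)phenyl]-5-oxopentyl}carbamate | CC(C)(C)OC(=O)NCCCCC(=O)c1c(OC)cc(O[Si](C(C)C)(C(C)C)C(C)C)cc1OC | intermediate
6 | racemic tert-butyl N-{5-[2,6-dimethoxy-4-(triisopropylsilyloxy)phenyl]-5-hydroxypentyl}carbamate (not isolated) | CC(C)(C)OC(=O)NCCCCC(O)c1c(OC)cc(O[Si](C(C)C)(C(C)C)C(C)C)cc1OC | intermediate
7 | racemic tert-butyl N-[5-hydroxy-5-(4-hydroxy-2,6-dimethoxyphenyl)pentyl]carbamate | CC(C)(C)OC(=O)NCCCCC(O)c1c(OC)cc(O)cc1OC | intermediate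
8 | tert-butyl N-[5-(2,6-dimethoxy-4-oxocyclohexa-2,5-dien-1-ylidene)pentyl]carbamate (para-quinone methide, not isolated) | CC(C)(C)OC(=O)NCCCCC=C1C(OC)=CC(=O)C=C1OC | intermediate
9 | tert-butyl (2R)-2-(4-hydroxy-2,6-dimethoxyphenyl)piperidine-1-carboxylate | CC(C)(C)OC(=O)N1CCCC[C@@H]1c1c(OC)cc(O)cc1OC | intermediate
10 | 3,5-dimethoxy-4-[(2R)-1-methylpiperidin-2-yl]phenol | CN1CCCC[C@@H]1c1c(OC)cc(O)cc1OC | intermediate
11 | 1-{6-hydroxy-2,4-dimethoxy-3-[(2R)-1-methylpiperidin-2-yl]phenyl}ethan-1-one | CN1CCCC[C@@H]1c1c(OC)cc(O)c(C(C)=O)c1OC | intermediate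
12 | benzoyl chloride | O=C(Cl)c1ccccc1 | starting material
13 | 1-{6-hydroxy-2,4-dimethoxy-3-[(2R)-1-methylpiperidin-2-yl]phenyl}-3-phenylpropane-1,3-dione | CN1CCCC[C@@H]1c1c(OC)cc(O)c(C(=O)CC(=O)c2ccccc2)c1OC | intermediate
14 | 5,7-dimethoxy-6-[(2R)-1-methylpiperidin-2-yl]-2-phenyl-4H-chromen-4-one | CN1CCCC[C@@H]1c1c(OC)cc2oc(-c3ccccc3)cc(=O)c2c1OC | intermediate
15 | 5,7-dihydroxy-6-[(2R)-1-methylpiperidin-2-yl]-2-phenyl-4H-chromen-4-one | CN1CCCC[C@@H]1c1c(O)cc2oc(-c3ccccc3)cc(=O)c2c1O | target

Total step count: 9. Longest linear sequence: 9 steps, from 3,5-dimethoxyphenol.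

Steps most likely to fail

Step 4 (Proposed new method). The enantioselectivity may be eroded by uncatalysed or adventitious-acid ionisation of the very electron-rich carbinol and by re-ionisation of the product. The quinone methide may also be consumed by intermolecular alkylation at the free ring positions of another molecule. The fallback uses known chemistry that avoids the quinone methide altogether and sets out from ketone 5. CF3CO2H in CH2Cl2 removes the Boc group, and on basification the amino ketone condenses to the cyclic imine 6-[2,6-dimethoxy-4-(triisopropylsilyloxy)phenyl]-2,3,4,5-tetrahydropyridine F1. Catalytic asymmetric reduction of this 2-aryl cyclic imine should give (2R)-2-[2,6-dimethoxy-4-(triisopropylsilyloxy)phenyl]piperidine F2. The options are hydrogenation with [Ir(cod)Cl]2 and a chiral bisphosphine such as f-Binaphane under H2, or an (R)-selective imine reductase. Reductive methylation with aqueous HCHO and NaBH(OAc)3 gives (2R)-2-[2,6-dimethoxy-4-(triisopropylsilyloxy)phenyl]-1-methylpiperidine F3. Desilylation with Bu4NF then rejoins the route at 10.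

Step 6. The Lewis acid may trigger heterolysis of the C2'–N bond on the trioxygenated ring, leading to racemisation or ring opening. The nitrogen may be acylated, or the ring acylated twice. The fallback sets out from 10 and works under non-acidic conditions. Magnesium-phenoxide-directed ortho-formylation (MgCl2, Et3N, paraformaldehyde, MeCN, 70 °C) should give 6-hydroxy-2,4-dimethoxy-3-[(2R)-1-methylpiperidin-2-yl]benzaldehyde F4. Addition of excess MeMgBr in THF at 0 °C gives 1-{6-hydroxy-2,4-dimethoxy-3-[(2R)-1-methylpiperidin-2-yl]phenyl}ethan-1-ol F5 as a mixture of carbinol epimers, used crude. Oxidation of this benzylic alcohol with MnO2 in CH2Cl2 rejoins the route at 11.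

Step 9. Cleavage of the C7 ether may stay incomplete at temperatures that keep C2' intact, or the configuration may be lost through reversible C–N ionisation on long exposure to the Lewis acid. The fallback sets out from 14 and splits the deprotection into two mechanistically different stages. BCl3 in CH2Cl2 at −78 to 0 °C removes only the C5 methyl by chelation to the C4 carbonyl, giving 5-hydroxy-7-methoxy-6-[(2R)-1-methylpiperidin-2-yl]-2-phenyl-4H-chromen-4-one F6. The remaining C7 ether is then cleaved by SN2 attack of a soft nucleophile (NaSEt, DMF, 100 °C) under non-acidic conditions, in which the neutral amine cannot act as a leaving group. This ends at the target 15.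

Further compounds
F1 | step 4 | 6-[2,6-dimethoxy-4-(triisopropylsilyloxy)phenyl]-2,3,4,5-tetrahydropyridine | COc1cc(O[Si](C(C)C)(C(C)C)C(C)C)cc(OC)c1C1=NCCCC1
F2 | step 4 | (2R)-2-[2,6-dimethoxy-4-(triisopropylsilyloxy)phenyl]piperidine | N1CCCC[C@@H]1c1c(OC)cc(O[Si](C(C)C)(C(C)C)C(C)C)cc1OC
F3 | step 4 | (2R)-2-[2,6-dimethoxy-4-(triisopropylsilyloxy)phenyl]-1-methylpiperidine | CN1CCCC[C@@H]1c1c(OC)cc(O[Si](C(C)C)(C(C)C)C(C)C)cc1OC
F4 | step 6 | 6-hydroxy-2,4-dimethoxy-3-[(2R)-1-methylpiperidin-2-yl]benzaldehyde | CN1CCCC[C@@H]1c1c(OC)cc(O)c(C=O)c1OC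
F5 | step 6 | 1-{6-hydroxy-2,4-dimethoxy-3-[(2R)-1-methylpiperidin-2-yl]phenyl}ethan-1-ol (mixture of carbinol epimers) | CN1CCCC[C@@H]1c1c(OC)cc(O)c(C(C)O)c1OC
F6 | step 9 | 5-hydroxy-7-methoxy-6-[(2R)-1-methylpiperidin-2-yl]-2-phenyl-4H-chromen-4-one | CN1CCCC[C@@H]1c1c(OC)cc2oc(-c3ccccc3)cc(=O)c2c1O
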